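The data come from a simulation for substances that don't exist, and the scatter is random.

In a one-step world a single rate writes the whole ledger, so I looked for such a rate in this flask.

| setting | north-east | north | flask |
|---|---|---|---|
| left-handed substrate | 0.050 M | 0.050 M | 0.050 M |
| right-handed substrate | 0.050 M | 0.050 M | 0.050 M |
| solid reagent | 0.040 M | 0.040 M | 0.0400 M |
| free catalyst | 1.7 mM | 2.6 mM | 1.2 mM |
| remark | run made earlier | run made earlier |  |
| time |  |  | 30 min |

| run | time / min | left-handed product / % |
|---|---|---|
| north-east | 1.33 | 0.8 |
| north-east | 2.00 | 1.3 |
| north-east | 3.00 | 2.4 |
| north-east | 5.00 | 3.9 |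
| north-east | 8.00 | 6.4 |
| north-east | 12.0 | 9.7 |
| north-east | 20.0 | 14.3 |
| north | 2.50 | 0.4 |
| north | 5.00 | 4.5 |
| north | 8.00 | 6.8 |
| north | 10.0 | 6.7 |
| north | 12.0 | 10.0 |
| north | 15.0 | 13.0 |
| north | 20.0 | 17.5 |

(standard deviation of a reading: 1 percentage point)

- amount of left-handed product at 30 min, in percent of the left-handed substrate and right-handed substrate together charged
- concentration of coupling partner in solution at 30 min, in percent of saturation

- free catalyst is single-handed; left-handed substrate and right-handed substrate are mirror images of each other, charged as a racemate, each of them at the stated concentration
- solid, in amounts per volume of the solution: solid reagent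
- steps that have been proposed: free catalyst + left-handed substrate <-> catalyst intermediate A; solid reagent <-> coupling partner; free catalyst + right-handed substrate <-> catalyst intermediate B; coupling partner + catalyst intermediate A -> free catalyst + left-handed product; coupling partner + catalyst intermediate B -> free catalyst + right-handed product
- at the start none of the solid reagent is in solution

1. The charge. The flask holds 0.0400 M of solid reagent against 0.100 M of the two substrates together, so the solid reagent is the limiting reagent. A mole of it ends as left-handed product, right-handed product, dissolved coupling partner or solid. On the percent scale asked, its charge is 40.0%.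

2. The shape. In the north-east run, a straight line through the last reading passes 5.72% at 8.00 min, within 1 percentage point of the 6.4% read there. So I took dc(left-handed product)/dt = w, constant in time, which integrates to c(left-handed product) = w·t.

3. The catalyst. At 20.0 min the north run read 17.5% and the north-east run 14.3%, so I read w as growing with free catalyst to the power 0.475. For the flask this gives 0.606 mM min⁻¹, the draw: left-handed product made per minute at a given catalyst charge.

4. The entry. My flask reckoning gave 18.2% at 30 min. Right-handed product went unread, but if it kept pace the two would total 36.4%, still below the solid's charge, so I let the line run. Coupling partner went unread too, and I gave it no number.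

5. The forecast said 16% and 65%, on grounds other than my line: "The slowdown in the north-east run roughly matches first-order loss of left-handed substrate".

6. The flask gave 19.4% and 40.5%.

    free catalyst + left-handed substrate ⇌ catalyst intermediate A (K = 17.7 M⁻¹, k = 1570 M⁻¹ min⁻¹)
    solid reagent ⇌ coupling partner, rate k2*(cs2 - [coupling partner]) while solid is left; crystals form when [coupling partner] > cs2 (solubility = 4.50 mM, k = 0.379 min⁻¹)
    free catalyst + right-handed substrate ⇌ catalyst intermediate B (K = 21.9 M⁻¹, k = 756 M⁻¹ min⁻¹)
    coupling partner + catalyst intermediate A → free catalyst + left-handed product (k = 1250 M⁻¹ min⁻¹)
    coupling partner + catalyst intermediate B → free catalyst + right-handed product (k = 515 M⁻¹ min⁻¹)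

The flask's books closed at 40.0 mM of 40 mM: left-handed product 19.4%, right-handed product 11.0%, solid 19.3% of its own charge, coupling partner 1.82 mM. The flask's own draw, on average over 30 min, was 0.647 mM min⁻¹, above my 0.606 mM min⁻¹. The neighbouring flask, stopped at 20 min, tests the line: my draw gives 12.1%, the flask's own draw 12.9%, and that flask held 13.1%. It also held 7.14% of right-handed product, with 49% of the solid reagent's charge still solid or dissolved.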